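(The numbers of this flask are assumed; the result is computed.)

I decided to leave the flask untouched and to reckon what it would hold once 20% of the Z had gone.

Z 0.50 mM; E 1.00 mM; Q 0.17 µM

    Q → D (k1 = 0.099 s⁻¹)
    Z + Q ⇌ Z.Q (K2 = 20000 M⁻¹, k2 = 8.1 × 10⁵ M⁻¹ s⁻¹)
    Z.Q → Q + J (k3 = 690 s⁻¹)
    E.Q → Q + X (k4 = 66 s⁻¹)
    E + Q ⇌ E.Q (K5 = 2900 M⁻¹, k5 = 2.6 × 10⁷ M⁻¹ s⁻¹)

- apparent order in E when 20% of the Z are converted (percent change of the rate of making J for one percent more E charged)

**Two bindings.** E left E.Q at 8970 s⁻¹, faster than E.Q turned over at 66 s⁻¹, so I took that binding as settled. Z.Q turned over at 690 s⁻¹, faster than Z left it at 40.5 s⁻¹, so the Z binding was not settled, and I used for each form its Michaelis constant, departures over arrival: 0.902 mM for Z and 0.347 mM for E.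

**What comes.** Z and E both turned over through free Q, so their ratio of paces, the selectivity factor, was 0.248. The fraction of E left was the fraction of Z left raised to that power, which gave 0.946 mM of E beside 0.400 mM of Z. D also formed through free Q, so its amount per Z used carried no E term, and I expected 17.0% of the catalyst as D.

**Adding E.** I carried E's share, 0.654: the part of Q, Z.Q and E.Q together that stands as E.Q. At fixed conversion Z and D carried no E term while E scaled with its charge, so the order in E was minus that share, −0.654, and extra E slowed the making of J.

**The result.** The forecast was −0.65, between −0.69 and −0.61, on the ground that “the E.Q term makes up roughly 65% of the steady-state enzyme denominator”; the simulation gave −0.65.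

**What stood.** With the charges as given, free Q met E at 26000 s⁻¹ and Z at 400 s⁻¹, and at 8.00 s E.Q held 54.3% of the catalyst against 8.86% as Z.Q. At 40.0 s, with Z at 43.3% and E at 81.2% of their charges, E's share reckoned to 0.653, and the forms standing then gave 0.653.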